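## Structural features

The target is a tetracycle built on a bicyclo[2.2.2]oct-2-ene. In the cage numbering used below, C1 is the carbinol bridgehead, C2=C3 the alkene bridge (C2 acyl-bearing, C3 oxygen-bearing), C4 the methyl bridgehead, C5 the cage ketone, C6 the methyl-bearing quaternary carbon next to it, C7 a CH and C8 the CMe2 carbon. An oxolane is fused over C7–C1–C6: a CH2–O arm leaves C7 and its oxygen ends on C6, a quaternary carbon alpha to the C5 ketone. A 2-phenyl-2,3-dihydro-4H-pyran-4-one is fused on C2=C3, which is its enol-ether double bond, with the ring oxygen on C3, the ring carbonyl on C2 and the phenyl-bearing carbon as the only stereocentre outside the cage. The cage carries four stereocentres, C7 (R), C1 (R), C6 (S) and C4 (R); C7, C1 and C6 are contiguous and all four are locked to one another by the bicycle, so the only free variables are the sense of the cage and the (S) benzylic carbon. Fragile groups are the vinylogous ester of the pyranone (addition–elimination, and opening to a cinnamoyl ketone that would racemise the benzylic carbon), the C1 carbinol beta to the enone carbonyl (retro-aldol in base) and, on the way, silyl enol ethers and an ethoxyalkyne. The real difficulty is the density of fully substituted carbons (C8, C4, C1, C6 and both alkene carbons) and above all the O–C6 bond: C6 is the alpha carbon of a ketone, a nucleophilic site that an alkoxide cannot etherify in the normal polarity. The key step exploits exactly this: C6 is the beta carbon of the C5=C6 silyl enol ether of the cage ketone and the hydroxymethyl oxygen on C7 is held 1,3 to it on the rigid bicycle, so one-electron oxidation of the enol ether lets that oxygen close the oxolane on C6.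

## Logic of the disconnections

**25 to 23 (through 24).** The ring O–C3 bond of the pyranone is cut. This bond forms by addition–elimination on an ethoxy enone under mild acid, and cutting it takes the benzylic stereocentre out of the ring so that it can be bought with 1. The forward step must free the benzylic hydroxyl of 23 without ionising or eliminating its C–O bond.

**23 to 22 (key step).** The oxolane O–C6 bond is cut. This is the one bond that ordinary polarity cannot make, and removing it opens the oxolane and turns the C5 ketone with its quaternary neighbour into a tetrasubstituted silyl enol ether. The forward step must oxidise only that enol ether and let the C7 hydroxymethyl group, not methanol, capture C6.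

**22 to 21.** No skeletal bond is cut: the C1 hydroxyl and the primary hydroxyl of 22 are tied into one benzylidene acetal. A simpler precursor with an acetate on the primary oxygen and a silyl ether on C1 was rejected for four reasons:
- the acetate would have to be removed with base in the presence of a silyl enol ether and a beta-silyloxy ketone;
- the hindered bridgehead silyl ether would have to come off at the very end;
- nothing in it fixes on which side of the dione the second enol ether forms;
- with a freely rotating arm, a methyl group of C8 shields each face of the diene.

The acetal answers all four, and it is removed by neutral hydrogenolysis, which must spare the enol ether and the benzylic silyl ether.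

**21 to 20 and 6.** The C3–C4 and C1–C2 bonds are cut in a Diels–Alder sense. This splits the cage into a dimedone-derived diene and an alkynone that already holds C2, C3, the ethoxy leaving group and the (S)-carbinol. The forward step must join the methyl-bearing diene terminus to the ethoxy-bearing alkyne carbon and must add to the diene face opposite the CH2O arm.

**6 to 3 and 4 (through 5), then 3 to 2 to 1.** The acyl–alkyne bond is cut, then the amide and the silyl ether are taken back. The carbinol carbon comes from 1 with its C–O bond untouched; the demand is a single addition of the acetylide and a work-up that does not hydrate the ynol ether.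

**20 to 18, and 18 to 16 and 8.** The O–Si bond and then the C–CH3 bond at the carbon alpha-prime to the ketone are cut. Both forward steps are kinetic alpha-prime deprotonations of a vinylogous ester; they must not touch the ring-fusion hydrogen gamma to the carbonyl.

**16 to 15 to 14.** The two acetal C–O bonds are cut, then the isobutyl enol ether is put back. Only the enol oxygen next to the CH2OH-bearing carbon can close a six-membered acetal, so this pair of steps moves the enol ether oxygen to the hindered side, where simple etherification would not put it.

**14 to 13, and 13 to 10 and 11.** The single enantiomer is taken back to the racemate, and the C–CH2OH bond is cut. The stereocentre is introduced without control and then resolved, because it is the only one the route has to supply beyond that of 1.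

**10 to 9, and 9 to 7 and 8.** The enol ether and the methyl group between the two carbonyls are removed. Since 9 is symmetric, only one enol ether can form.

## Other disconnections considered

**Alternative 1:** The cut is at C5–C4 and C6–C1. A 3-benzyloxycyclohexenone carrying a phenyl lactate ether on its CH2O arm, A2, would be treated with KN(SiMe3)2: its alpha-prime enolate would acylate itself with the phenyl ester, and the new alpha-alkoxy ketone enolate would add across the ring to the benzyloxy-bearing enone carbon to give the bridgehead benzyl ether cage diketone A1.
- In its favour: the bicycle, the oxolane and the C6 stereocentre would arise in one flask, and the O–C6 bond would be an ordinary ether made early, with no oxidant and no cell. On redox economy and rings per step this is the better plan.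
- Against it: A2 needs the enol-ether oxygen next to the CH2O-bearing carbon, the same regiochemical problem as in the chosen route, but without the acetal device, because the primary oxygen is already alkylated. The acylation gives a 1,3-diketone that cannot be deprotonated between its carbonyls, so it is driven only by the poor nucleophilicity of phenoxide and by the Michael step that follows. A1 still lacks the whole pyranone, which would need a C-acylation at C2, a cyclodehydration and a late hydrogenolysis of the bridgehead benzyl ether next to the benzylic ring C–O bond.
- Comparison: on structure it builds more per step; on mechanism it is purely polar but rests on an unfavourable Claisen equilibrium; on step economy the several steps after A1 outweigh the gain, against one step after 23.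

**Alternative 2:** The cut is at the C2–acyl bond and the ring O–C3 bond. The lithium enolate (LiN(SiMe3)2) of the bridgehead silyl ether cage diketone A4 would open (S)-4-phenyloxetan-2-one A5 at its acyl carbon, and acid would then condense the freed benzylic hydroxyl onto the C3 carbonyl to give A3, the bridgehead tert-butyldimethylsilyl ether of 25.
- In its favour: the carbinol arrives late as a small chiral fragment, and A4 has a single enolisable carbon, so the regiochemistry of the union is not in doubt. On this point it is the equal of the chosen Diels–Alder step or better, and it avoids an ethoxyalkyne.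
- Against it: benzylic beta-lactones are prone to alkyl–oxygen opening (inversion, wrong connectivity); the cyclodehydration competes with dehydration to a cinnamoyl ketone, which threatens the (S) centre; the bridgehead silyl ether must still be removed. Above all, A4 already contains the oxolane, so the O–C6 bond is only postponed.
- Comparison: structurally it is a good endgame but not a solution to the hard bond; mechanistically it is polar and simple; in steps it equals the chosen endgame but needs a separate synthesis of A4.

**Alternative 3:** The cut is at C4–C3 and C2–C1. The potassium enolate (KN(SiMe3)2) of the 6-oxabicyclo[3.2.1]octane diketone A7 would add through its methyl-bearing carbon to the ethoxy-bearing carbon of alkynone 6, and the allenolate would close on the one-carbon-bridge ketone to give A6, which is the same compound as 23.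
- In its favour: it reaches 23 in one polar step from A7 and 6, without a silyl enol ether, hydrogenolysis or electrolysis. On steps from its substrate it is better than the chosen plan. The O–C6 bond would be made on a 2-methyl-1,3-dione, whose central carbon is easier to oxidise than a hindered enol ether; this too is a point in its favour.
- Against it: A7 is a non-enolisable 1,3-diketone in a strained bicycle and is open to retro-Claisen cleavage by base. The strong base also threatens the beta-silyloxy ketone of 6 (elimination). The aldol onto the hindered bridge ketone is reversible (the product is a beta-hydroxy enone), and the Michael step must form the C4 quaternary centre next to CMe2 from a hindered enolate.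
- Comparison: on structure and step count it is at least the equal of the chosen plan; on mechanism the chosen sequence keeps every sensitive group under neutral or weakly acidic conditions, and that decided the choice.

Key step: step 14

Assumption: in step 7 the lipase is taken to acylate the (S)-alcohol faster, so that (R)-14 is the recovered alcohol; the opposite preference is covered by the fallback for step 7.

Check on configuration: C7 is (R) from 14 to 25 and the carbinol carbon is (S) from 1 to 25, because no bond to either centre is broken; the cage centres of 21, 22 and 23 match those of 25.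

## Steps

Step 1
Reactants: 1 ethyl (S)-3-hydroxy-3-phenylpropanoate
Product: 2 ethyl (S)-3-[(tert-butyldimethylsilyl)oxy]-3-phenylpropanoate
Conditions: t-BuMe2SiCl, imidazole, DMF, rt
Reagents that add atoms: tert-butyldimethylsilyl chloride, CC(C)(C)[Si](C)(C)Cl
Why: Silyl ether formation on a secondary alcohol; the stereocentre is not involved, and the ether is needed to carry the carbinol through amide formation and acetylide addition.

Step 2
Reactants: 2 ethyl (S)-3-[(tert-butyldimethylsilyl)oxy]-3-phenylpropanoate
Product: 3 (S)-3-[(tert-butyldimethylsilyl)oxy]-N-methoxy-N-methyl-3-phenylpropanamide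
Conditions: MeNH(OMe)·HCl, i-PrMgCl, THF, −20 → 0 °C
Reagents that add atoms: N,O-dimethylhydroxylamine hydrochloride, CNOC.Cl
Why: Aminolysis of the ester by the chloromagnesium amide (Weinreb amide formation); the low temperature should suppress loss of the beta-silyloxy group by elimination.

Step 3
Reactants: 3 (S)-3-[(tert-butyldimethylsilyl)oxy]-N-methoxy-N-methyl-3-phenylpropanamide; 4 ethoxyacetylene
Product: 6 (S)-5-[(tert-butyldimethylsilyl)oxy]-1-ethoxy-5-phenylpent-1-yn-3-one, via lithium ethoxyacetylide 5 (not isolated)
Conditions: 4, n-BuLi, THF, −78 °C; then 3, −78 → −30 °C; aq. NH4Cl, 0 °C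
Reagents that add atoms: none
Why: Weinreb ketone synthesis: the acetylide adds once because the chelated tetrahedral intermediate collapses only on work-up; a cold buffered quench should keep the ynol ether from hydration.

Step 4
Reactants: 7 dimedone (5,5-dimethylcyclohexane-1,3-dione); 8 iodomethane
Product: 9 2,5,5-trimethylcyclohexane-1,3-dione
Conditions: K2CO3, acetone, reflux
Reagents that add atoms: none
Why: C-alkylation of the 1,3-dione enolate at the carbon between the carbonyls; any O-methyl enol ether formed beside it is separated or hydrolysed back.

Step 5
Reactants: 9 2,5,5-trimethylcyclohexane-1,3-dione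
Product: 10 3-isobutoxy-2,5,5-trimethylcyclohex-2-en-1-one
Conditions: i-BuOH, TsOH·H2O (cat.), toluene, reflux, Dean–Stark
Reagents that add atoms: 2-methylpropan-1-ol, CC(C)CO
Why: Acid-catalysed enol etherification with azeotropic removal of water; 9 is symmetric, so only one vinylogous ester can form.

Step 6
Reactants: 10 3-isobutoxy-2,5,5-trimethylcyclohex-2-en-1-one; 11 formaldehyde (monomer, from cracked paraformaldehyde)
Product: 13 rac-6-(hydroxymethyl)-3-isobutoxy-2,5,5-trimethylcyclohex-2-en-1-one, via lithium enolate 12 (not isolated)
Conditions: LiN(i-Pr)2, THF, −78 °C; CH2O (gas), −78 → −40 °C; aq. NH4Cl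
Reagents that add atoms: none
Why: Stork–Danheiser logic: kinetic alpha-prime deprotonation of the vinylogous ester, then aldol addition to formaldehyde; the new stereocentre is formed as the racemate.

Step 7
Reactants: 13 rac-6-(hydroxymethyl)-3-isobutoxy-2,5,5-trimethylcyclohex-2-en-1-one
Product: 14 (R)-6-(hydroxymethyl)-3-isobutoxy-2,5,5-trimethylcyclohex-2-en-1-one
Conditions: lipase (Burkholderia cepacia, immobilised), vinyl acetate, t-BuOMe, 30 °C, run just past half conversion; chromatography
Reagents that add atoms: none
Why: Lipase-catalysed kinetic resolution by irreversible transesterification of a primary alcohol with a beta stereocentre; running slightly past half conversion should leave the slow (R)-alcohol in high enantiomeric purity, and the neutral conditions cannot epimerise the carbon alpha to the ketone.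

Step 8
Reactants: 14 (R)-6-(hydroxymethyl)-3-isobutoxy-2,5,5-trimethylcyclohex-2-en-1-one
Product: 15 (R)-4-(hydroxymethyl)-2,5,5-trimethylcyclohexane-1,3-dione
Conditions: HCl (1 M aq.), THF, 0 °C → rt
Reagents that add atoms: water, O
Why: Hydrolysis of the vinylogous ester by addition–elimination of water at the enol-ether carbon; cold dilute acid should avoid dehydration of the beta-hydroxymethyl ketone and enolisation towards the stereocentre.

Step 9
Reactants: 15 (R)-4-(hydroxymethyl)-2,5,5-trimethylcyclohexane-1,3-dione
Product: 16 (2R,4aR)-5,5,8-trimethyl-2-phenyl-4a,5-dihydro-4H-1,3-benzodioxin-7(6H)-one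
Conditions: PhCH(OMe)2, camphorsulfonic acid (cat.), CH2Cl2, 5 Å sieves, rt
Reagents that add atoms: benzaldehyde dimethyl acetal, COC(OC)c1ccccc1
Why: Acid-catalysed acetalisation of the primary hydroxyl and the adjacent enol hydroxyl, the vinylogous counterpart of dioxanone formation from beta-hydroxy acids; only the enol oxygen next to the CH2OH-bearing carbon can close the six-membered ring, which fixes the enol ether on that side, and the acetal carbon should settle with phenyl equatorial (cis to the ring-fusion hydrogen).

Step 10
Reactants: 16 (2R,4aR)-5,5,8-trimethyl-2-phenyl-4a,5-dihydro-4H-1,3-benzodioxin-7(6H)-one; 8 iodomethane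
Product: 18 (2R,4aR)-5,5,6,8-tetramethyl-2-phenyl-4a,5-dihydro-4H-1,3-benzodioxin-7(6H)-one (both C6 epimers), via lithium enolate 17 (not isolated)
Conditions: LiN(i-Pr)2, THF, −78 °C; MeI, DMPU, −78 → −30 °C
Reagents that add atoms: none
Why: Stork–Danheiser alkylation: the carbonyl-directed kinetic deprotonation takes the alpha-prime CH2 and not the ring-fusion CH; the configuration at C6 is irrelevant because that carbon becomes trigonal in the next step.

Step 11
Reactants: 18 (2R,4aR)-5,5,6,8-tetramethyl-2-phenyl-4a,5-dihydro-4H-1,3-benzodioxin-7(6H)-one
Product: 20 tert-butyldimethyl{[(2R,4aR)-5,5,6,8-tetramethyl-2-phenyl-4a,5-dihydro-4H-1,3-benzodioxin-7-yl]oxy}silane, via lithium enolate 19 (not isolated)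
Conditions: LiN(i-Pr)2, THF, −78 °C; t-BuMe2SiCl, DMPU, −78 → 0 °C; non-aqueous work-up
Reagents that add atoms: tert-butyldimethylsilyl chloride, CC(C)(C)[Si](C)(C)Cl
Why: Kinetic alpha-prime enolisation and O-silylation give the cross-conjugated silyl dienol ether; because the other enol oxygen is held in the acetal, the diene can form only in the C8a=C8–C7=C6 sense and C4a stays a stereocentre.

Step 12
Reactants: 20 tert-butyldimethyl{[(2R,4aR)-5,5,6,8-tetramethyl-2-phenyl-4a,5-dihydro-4H-1,3-benzodioxin-7-yl]oxy}silane; 6 (S)-5-[(tert-butyldimethylsilyl)oxy]-1-ethoxy-5-phenylpent-1-yn-3-one
Product: 21 cycloadduct: bicyclo[2.2.2]octa-2,5-diene with the C1–O and C7–CH2–O oxygens joined in a benzylidene acetal, 3-ethoxy, 4,6,8,8-tetramethyl, 5-(tert-butyldimethylsilyl)oxy and a 2-[(S)-3-(tert-butyldimethylsilyl)oxy-3-phenylpropanoyl] group; C7 (R), CH2O arm syn to the C5=C6 bridge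
Conditions: toluene (concentrated), BHT (cat.), 80 °C, sealed tube
Reagents that add atoms: none
Why: Diels–Alder reaction of a 1,3-dioxygenated diene with an ynone: the methyl-bearing terminus, beta to the silyloxy group and vinylogous to the acetal oxygen, is the nucleophilic end and bonds to the ethoxy-bearing beta carbon of the ynone. The fused dioxane holds the CH2O arm pseudo-equatorial, so one diene face carries only the axial ring-fusion hydrogen and the other an axial C5 methyl; addition to the open face sets C1 and C4 relative to C7. The temperature stays below the range in which ethoxyalkynes lose ethylene and the adduct could undergo Alder–Rickert cleavage.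

Step 13
Reactants: 21 cycloadduct (benzylidene acetal)
Product: 22 (S)-3-[(tert-butyldimethylsilyl)oxy]-1-[5-(tert-butyldimethylsilyl)oxy-3-ethoxy-1-hydroxy-7-(hydroxymethyl)-4,6,8,8-tetramethylbicyclo[2.2.2]octa-2,5-dien-2-yl]-3-phenylpropan-1-one; C7 (R), CH2OH syn to the C5=C6 bridge
Conditions: H2 (1 atm), Pd/C, NaHCO3, EtOAc, rt; stopped after two equivalents of H2
Reagents that add atoms: none
Why: Hydrogenolysis of a benzylidene acetal under neutral conditions frees both hydroxyls; the tetrasubstituted enol-ether and push–pull alkenes should not be reduced, NaHCO3 takes up acid traces that would hydrolyse the enol ether, and the silylated benzylic C–O bond should react much more slowly than the acetal.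

Step 14
Reactants: 22 bicyclo[2.2.2]octadiene silyl enol ether with free C1 hydroxyl and free hydroxymethyl group
Product: 23 (S)-3-[(tert-butyldimethylsilyl)oxy]-1-(cage)-3-phenylpropan-1-one, cage = 3-ethoxy-1-hydroxy-4,6,8,8-tetramethyl-5-oxobicyclo[2.2.2]oct-2-en-2-yl with a C7–CH2–O–C6 oxolane bridge
Conditions: reticulated vitreous carbon anode, Pt cathode, undivided cell, constant current (ca. 2.2 F per mol); LiClO4 (0.1 M), 2,6-lutidine, MeOH–CH2Cl2 1:4, rt
Reagents that add atoms: none
Why: At the carbon anode the tetrasubstituted silyl enol ether, the most electron-rich pi system of 22, loses one electron to give a radical cation spread over the oxygen, C5 and C6. The hydroxymethyl oxygen on C7 adds to C6 and 2,6-lutidine takes the proton; the alpha-silyloxy radical left at C5 is oxidised a second time to a silyloxocarbenium ion, which passes its silyl group to methanol and leaves the cage ketone. The closest known reaction types are the anodic coupling of enol-ether radical cations with tethered alcohols to give tetrahydrofurans and the anodic alpha-alkoxylation of silyl enol ethers in methanol. The oxolane closes in the 5-exo-trig mode, the attacked carbon C6 lying in the new ring and C5 outside it. The new quaternary stereocentre is controlled by the cage alone: the arm on C7 can reach only the face of C6 that looks towards the C7–C8 bridge, so the methyl group ends on the face towards the alkene bridge. The step needs chemoselective oxidation, which the substrate secures because the second alkene is a beta-ethoxy enone whose acyl group lowers its donor level and the arene and silyl ethers are harder still to oxidise. It also needs the tethered hydroxyl to outrun methanol, which the rigid 1,3 placement provides, while the C1 hydroxyl could only close an oxirane and should not compete. Lutidine and a low current density keep the medium near neutral, so the enol ether is not simply solvolysed and the beta-silyloxy ketone does not eliminate.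

Step 15
Reactants: 23 oxolane cage ketone with ethoxy enone and silylated (S)-carbinol
Product: 25 CNP0322161.1 (target), via hydroxy enone 24 (not isolated)
Conditions: HF (48% aq.), MeCN, 0 °C → rt; then CF3CO2H, rt
Reagents that add atoms: none
Why: HF removes the secondary silyl ether; the freed benzylic hydroxyl adds to the ethoxy-bearing enone carbon (6-endo-trig oxa-Michael) and ethanol is expelled, the acid-mediated closure of beta-hydroxy beta-prime-alkoxy enones to dihydropyranones. The C–O bond of the benzylic carbon is never broken, so it stays (S), and the C1 carbinol is a bridgehead and cannot eliminate.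

## Compound list

1 | ethyl (S)-3-hydroxy-3-phenylpropanoate | CCOC(=O)C[C@H](O)c1ccccc1 | starting material
2 | ethyl (S)-3-[(tert-butyldimethylsilyl)oxy]-3-phenylpropanoate | CCOC(=O)C[C@@H](c1ccccc1)O[Si](C)(C)C(C)(C)C | intermediate
3 | (S)-3-[(tert-butyldimethylsilyl)oxy]-N-methoxy-N-methyl-3-phenylpropanamide | CON(C)C(=O)C[C@@H](c1ccccc1)O[Si](C)(C)C(C)(C)C | intermediate
4 | ethoxyacetylene | CCOC#C | starting material
5 | lithium ethoxyacetylide (formed in the flask) | CCOC#C[Li] | intermediate
6 | (S)-5-[(tert-butyldimethylsilyl)oxy]-1-ethoxy-5-phenylpent-1-yn-3-one | CCOC#CC(=O)C[C@@H](c1ccccc1)O[Si](C)(C)C(C)(C)C | intermediate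
7 | dimedone | CC1(C)CC(=O)CC(=O)C1 | starting material
8 | iodomethane | CI | starting material
9 | 2,5,5-trimethylcyclohexane-1,3-dione | CC1C(=O)CC(C)(C)CC1=O | intermediate
10 | 3-isobutoxy-2,5,5-trimethylcyclohex-2-en-1-one | CC(C)COC1=C(C)C(=O)CC(C)(C)C1 | intermediate
11 | formaldehyde | C=O | starting material
12 | lithium enolate of 10 (formed in the flask) | CC(C)COC1=C(C)C(O[Li])=CC(C)(C)C1 | intermediate
13 | rac-6-(hydroxymethyl)-3-isobutoxy-2,5,5-trimethylcyclohex-2-en-1-one | CC(C)COC1=C(C)C(=O)C(CO)C(C)(C)C1 | intermediate
14 | (R)-6-(hydroxymethyl)-3-isobutoxy-2,5,5-trimethylcyclohex-2-en-1-one | CC(C)COC1=C(C)C(=O)[C@@H](CO)C(C)(C)C1 | intermediate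
15 | (R)-4-(hydroxymethyl)-2,5,5-trimethylcyclohexane-1,3-dione (drawn as an enol) | CC1=C(O)[C@@H](CO)C(C)(C)CC1=O | intermediate
16 | (2R,4aR)-5,5,8-trimethyl-2-phenyl-4a,5-dihydro-4H-1,3-benzodioxin-7(6H)-one | CC1=C2O[C@H](c3ccccc3)OC[C@H]2C(C)(C)CC1=O | intermediate
17 | lithium enolate of 16 (formed in the flask) | CC1=C2O[C@H](c3ccccc3)OC[C@H]2C(C)(C)C=C1O[Li] | intermediate
18 | (2R,4aR)-5,5,6,8-tetramethyl-2-phenyl-4a,5-dihydro-4H-1,3-benzodioxin-7(6H)-one, both C6 epimers | CC1=C2O[C@H](c3ccccc3)OC[C@H]2C(C)(C)C(C)C1=O | intermediate
19 | lithium enolate of 18 (formed in the flask) | CC1=C2O[C@H](c3ccccc3)OC[C@H]2C(C)(C)C(C)=C1O[Li] | intermediate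
20 | tert-butyldimethyl{[(2R,4aR)-5,5,6,8-tetramethyl-2-phenyl-4a,5-dihydro-4H-1,3-benzodioxin-7-yl]oxy}silane | CC1=C2O[C@H](c3ccccc3)OC[C@H]2C(C)(C)C(C)=C1O[Si](C)(C)C(C)(C)C | intermediate
21 | cycloadduct: benzylidene acetal of the bicyclo[2.2.2]octadiene silyl enol ether carrying the ethoxy enone and the silylated (S)-hydroxy ketone chain | CC1(C)[C@@H]2CO[C@@H](c3ccccc3)O[C@]24C(C)=C(O[Si](C)(C)C(C)(C)C)[C@@]1(C)C(OCC)=C4C(=O)C[C@@H](c1ccccc1)O[Si](C)(C)C(C)(C)C | intermediate
22 | key-step precursor: bicyclo[2.2.2]octadiene silyl enol ether with free C1 hydroxyl and free hydroxymethyl group | CC1(C)[C@H](CO)[C@]2(O)C(C)=C(O[Si](C)(C)C(C)(C)C)[C@@]1(C)C(OCC)=C2C(=O)C[C@@H](c1ccccc1)O[Si](C)(C)C(C)(C)C | intermediate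
23 | key-step product: oxolane-closed cage ketone with ethoxy enone, free C1 hydroxyl and silylated (S)-carbinol | CC1(C)[C@@H]2CO[C@]3(C)C(=O)[C@@]1(C)C(OCC)=C(C(=O)C[C@@H](c4ccccc4)O[Si](C)(C)C(C)(C)C)[C@]23O | intermediate
24 | desilylated hydroxy enone (formed in the flask) | CC1(C)[C@@H]2CO[C@]3(C)C(=O)[C@@]1(C)C(OCC)=C(C(=O)C[C@H](O)c4ccccc4)[C@]23O | intermediate
25 | CNP0322161.1 | CC1(C)[C@@H]2CO[C@]3(C)C(=O)[C@@]1(C)C1=C(C(=O)C[C@@H](c4ccccc4)O1)[C@]23O | target

## Step count and least certain steps

Total step count: 15 (steps 1–3 give 6, steps 4–11 give 20, steps 12–15 join the fragments and finish).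
Longest linear sequence: 12 steps (7 to 25, steps 4–15).

**Step 14 (key step).** What is most likely to go wrong is solvolysis of the silyl enol ether by methanol and cathodically formed methoxide before it is oxidised, which would give the C6–H ketone; a second risk is cycloreversion of the radical cation of the strained diene with loss of the C7–C8 alkene. Fallback (from 22, back at 23): the bond is made by a two-electron route without a cell. With PhIO and BF3·OEt2 in CH2Cl2 at −40 °C the enol ether should attack the trivalent iodine, the hydroxymethyl oxygen should displace iodobenzene from C6 on the only face it can reach, and the silyl group should leave from the C5 oxygen. This is the known alpha-alkoxylation of silyl enol ethers by iodosylbenzene in intramolecular form; no new isolable compound is made.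

**Step 12.** The donor-substituted alkynone may react too slowly at the temperature the ethoxyalkyne tolerates, since the first bond must form at a diene terminus flanked by CMe2; forcing invites loss of ethylene from the ynol ether and Alder–Rickert cleavage of the adduct. Fallback (from 18, back at 21): an anionic Michael–Michael annulation at low temperature. Enolate 19, generated as in step 11, is treated with 6 at −78 °C; its methyl-bearing carbon should add to the ethoxy-bearing alkyne carbon and the allenolate should close on the acetal-bearing enone carbon. The resulting lithium enolate of the cage ketone F1 is silylated in the same flask with t-BuMe2SiCl to give 21.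

**Step 13.** Competing hydrogenolysis of the benzylic C–O bond of the side-chain silyl ether, or protodesilylation of the enol ether on the catalyst, would destroy the (S) centre or the key-step substrate. Fallback (from 20 and 5, back at 24): the benzylic C–O bond is kept out of the hydrogenolysis by bringing the carbinol in afterwards. Acylation of 5 with N-methoxy-N-methylacetamide gives 4-ethoxybut-3-yn-2-one F2. Cycloaddition with 20 as in step 12 gives the 2-acetyl cycloadduct F3, hydrogenolysis gives the 2-acetyl diol F4, and anodic cyclisation as in step 14 gives the 2-acetyl oxolane ketone F5, whose only enolisable position is the acetyl methyl group. A boron aldol reaction of F5 with benzaldehyde (Ipc2BCl of the sense that leads to the (S)-carbinol, Et3N, Et2O, −78 °C) should give 24 after removal of the minor carbinol epimer; step 15 then follows without the HF treatment.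

**Step 7.** The lipase may discriminate poorly at a stereocentre flanked by a quaternary carbon, or may prefer the other enantiomer. Fallback (from 13, back at 14): classical resolution through covalent diastereomers that are cleaved without base. Racemic 13 is converted with (S)-1-phenylethyl chloroformate and pyridine into two diastereomeric carbonates, which are separated by crystallisation or chromatography. Hydrogenolysis (H2, Pd/C, EtOAc) of the carbonate of the (R)-alcohol F6 returns 14.

**Step 9.** Intermolecular enol-ether formation with the liberated methanol, or acid-promoted dehydration of the beta-hydroxymethyl ketone, may compete with ring closure to the cyclic acetal. Fallback (from 15, back at 16): aprotic, kinetically controlled acetalisation in place of the acid equilibrium. 15 is silylated on both hydroxyls (Me3SiCl, Et3N) to the bis(trimethylsilyl) derivative F7, whose enol-silyl regioisomers interconvert under the next conditions. F7 is treated with benzaldehyde and catalytic Me3SiOSO2CF3 in CH2Cl2 at −78 °C; only the isomer silylated on the oxygen next to the CH2O arm can close the six-membered acetal, so the mixture should funnel to 16.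

## Further compounds

F0 | step 14 | none | none
F1 | step 12 | lithium enolate of the C5 ketone corresponding to 21 | CC1(C)[C@@H]2CO[C@@H](c3ccccc3)O[C@]24C(C)=C(O[Li])[C@@]1(C)C(OCC)=C4C(=O)C[C@@H](c1ccccc1)O[Si](C)(C)C(C)(C)C
F2 | step 13 | 4-ethoxybut-3-yn-2-one | CCOC#CC(C)=O
F3 | step 13 | 2-acetyl analogue of cycloadduct 21 | CC1(C)[C@@H]2CO[C@@H](c3ccccc3)O[C@]24C(C)=C(O[Si](C)(C)C(C)(C)C)[C@@]1(C)C(OCC)=C4C(C)=O
F4 | step 13 | 2-acetyl analogue of diol 22 | CC1(C)[C@H](CO)[C@]2(O)C(C)=C(O[Si](C)(C)C(C)(C)C)[C@@]1(C)C(OCC)=C2C(C)=O
F5 | step 13 | 2-acetyl analogue of oxolane ketone 23 | CC1(C)[C@@H]2CO[C@]3(C)C(=O)[C@@]1(C)C(OCC)=C(C(C)=O)[C@]23O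
F6 | step 7 | [(1R)-4-isobutoxy-3,6,6-trimethyl-2-oxocyclohex-3-en-1-yl]methyl (1S)-1-phenylethyl carbonate | CC(C)COC1=C(C)C(=O)[C@@H](COC(=O)O[C@@H](C)c2ccccc2)C(C)(C)C1
F7 | step 9 | bis(trimethylsilyl) derivative of 15 (one enol-silyl regioisomer shown) | CC1=C(O[Si](C)(C)C)[C@@H](CO[Si](C)(C)C)C(C)(C)CC1=O
A1 | alternative 1 | bridgehead benzyl ether cage diketone with CH2 at C2 | CC1(C)[C@@H]2CO[C@]3(C)C(=O)[C@@]1(C)C(=O)C[C@]23OCc1ccccc1
A2 | alternative 1 | phenyl 2-{[(1R)-2-(benzyloxy)-5,6,6-trimethyl-4-oxocyclohex-2-en-1-yl]methoxy}propanoate | CC(OC[C@@H]1C(OCc2ccccc2)=CC(=O)C(C)C1(C)C)C(=O)Oc1ccccc1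
A3 | alternative 2 | bridgehead tert-butyldimethylsilyl ether of 25 | CC1(C)[C@@H]2CO[C@]3(C)C(=O)[C@@]1(C)C1=C(C(=O)C[C@@H](c4ccccc4)O1)[C@]23O[Si](C)(C)C(C)(C)C
A4 | alternative 2 | bridgehead tert-butyldimethylsilyl ether cage diketone with CH2 at C2 | CC1(C)[C@@H]2CO[C@]3(C)C(=O)[C@@]1(C)C(=O)C[C@]23O[Si](C)(C)C(C)(C)C
A5 | alternative 2 | (S)-4-phenyloxetan-2-one | O=C1C[C@@H](c2ccccc2)O1
A6 | alternative 3 | ethoxy-enone cage carbinol with silylated (S)-hydroxy ketone chain (identical with 23) | CC1(C)[C@@H]2CO[C@]3(C)C(=O)[C@@]1(C)C(OCC)=C(C(=O)C[C@@H](c4ccccc4)O[Si](C)(C)C(C)(C)C)[C@]23O
A7 | alternative 3 | 6-oxabicyclo[3.2.1]octane diketone with the oxolane already closed | CC1C(=O)[C@@]2(C)OC[C@H](C2=O)C1(C)C
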